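**Strategy**

The oxane ring is opened at C5–C6: C6, the lone methylene between O1 and the stereocentre C5, is read as a formaldehyde carbon, and the C2 acrylate as a Morita–Baylis–Hillman retron. One catalytic asymmetric step sets C2; the key step then ionises a MEM ether of that carbinol to an oxocarbenium ion that is captured by a tethered allylsilane. In one operation this forms C5–C6, closes the ring, relays C2 to C5 through a chair (trans-2,5, both substituents equatorial) and unveils a C5 vinyl group. The precursor is an open-chain, MEM-protected Baylis–Hillman adduct with a terminal allylsilane. B-alkyl Suzuki coupling of the vinyl group with an (R)-configured vinyl iodide completes the skeleton.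

Key step: step 5

Assumptions and conventions:
- Oxane numbering: O1, C2 (acrylate-bearing), C3, C4, C5 (side-chain-bearing), C6 (OCH2). MEM = 2-methoxyethoxymethyl.
- Compounds 1, 2, 4, 10 and 13 and the organocatalyst β-isocupreidine are taken as purchasable.
- Step 1 is expected to give mainly the (E)-allylsilane; any (Z)-isomer is carried along, because step 5 erases the alkene geometry and both isomers should converge on 9.

**Fragment A (oxane)**

Step 1
Reactants: 1 pent-4-enal; 2 allyltrimethylsilane
Product: 3 (4E)-6-(trimethylsilyl)hex-4-enal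
Conditions: 2 (3 equiv), second-generation Grubbs catalyst (2 mol%), CH2Cl2, 40 °C
Reagents that add atoms: none
Why: Olefin cross-metathesis between two unhindered terminal alkenes releases ethene and, with 2 in excess, should give the cross product with the (E)-alkene predominating under thermodynamic control, while the aldehyde is tolerated by the ruthenium carbene.

Step 2
Reactants: 3 (4E)-6-(trimethylsilyl)hex-4-enal; 4 1,1,1,3,3,3-hexafluoropropan-2-yl prop-2-enoate
Product: 5 1,1,1,3,3,3-hexafluoropropan-2-yl (3R,6E)-3-hydroxy-2-methylidene-8-(trimethylsilyl)oct-6-enoate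
Conditions: β-isocupreidine (0.1 equiv), 4 (1.3 equiv), DMF, −55 °C
Reagents that add atoms: none
Why: Asymmetric Morita–Baylis–Hillman reaction in which the quinuclidine nitrogen of β-isocupreidine adds to the activated acrylate 4 and the catalyst's phenolic OH hydrogen-bonds the aldehyde in the aldol and elimination stages, so that the (R)-carbinol (the future C2) should form with high enantioselectivity, the allylsilane being inert to the amine.

Step 3
Reactants: 5 1,1,1,3,3,3-hexafluoropropan-2-yl (3R,6E)-3-hydroxy-2-methylidene-8-(trimethylsilyl)oct-6-enoate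
Product: 6 methyl (3R,6E)-3-hydroxy-2-methylidene-8-(trimethylsilyl)oct-6-enoate
Conditions: NaOMe (0.2 equiv), MeOH, 0 °C
Reagents that add atoms: methanol, CO
Why: Transesterification of the activated hexafluoroisopropyl ester by methoxide is fast at 0 °C and leaves the carbinol stereocentre, the acrylate and the allylsilane untouched.

Step 4
Reactants: 6 methyl (3R,6E)-3-hydroxy-2-methylidene-8-(trimethylsilyl)oct-6-enoate
Product: 7 methyl (3R,6E)-3-[(2-methoxyethoxy)methoxy]-2-methylidene-8-(trimethylsilyl)oct-6-enoate
Conditions: MEMCl, iPr2NEt, CH2Cl2, 0 °C to rt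
Reagents that add atoms: 2-methoxyethoxymethyl chloride (MEMCl), COCCOCCl
Why: O-Alkylation of the secondary alcohol with the α-chloro ether (MEM protection) proceeds under a hindered, non-nucleophilic amine base, so neither SN2′ attack on the acrylate nor epimerisation is expected.

Step 5
Reactants: 7 methyl (3R,6E)-3-[(2-methoxyethoxy)methoxy]-2-methylidene-8-(trimethylsilyl)oct-6-enoate
Product: 9 methyl 2-[(2R,5R)-5-ethenyloxan-2-yl]prop-2-enoate, via oxocarbenium ion 8 (not isolated)
Conditions: TiCl4 (2 equiv), 2,6-di-tert-butyl-4-methylpyridine (0.2 equiv), CH2Cl2, −78 to −40 °C; aq. NaHCO3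
Reagents that add atoms: none
Why: TiCl4 chelates the MEM oxygens and expels the 2-methoxyethoxy group, leaving the oxocarbenium ion 8 (O1=C6H2+), whose carbon is attacked by the γ-carbon (C5) of the allylsilane, after which the β-silyl cation loses its silyl group to chloride (anti SE2′) and the alkene reappears as the C5 vinyl group. The closest known reaction type is the intramolecular Hosomi–Sakurai (allylsilane-terminated Prins-type) cyclisation of MEM ethers of hydroxy allylsilanes to 3-vinyl cyclic ethers. The oxane ring closes in a 6-exo-trig mode with respect to the allylsilane C=C, the O1=C6 unit lying inside the ring. The new stereocentre C5 is controlled by C2 through a chair-like transition state in which the C2 substituent and the reacting alkene are both equatorial, which should give the trans-2,5 product (2R,5R for the vinyl compound). The step needs ionisation towards O1=C6H2+ and not loss of the whole MEM group, which titanium chelation to the methoxyethoxy arm secures; it needs attack at C5 and not 7-endo closure, which β-silyl stabilisation of the exocyclic cation secures; and it needs an inert acrylate, which its electron-poor character secures.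

**Fragment B (side chain)**

Step 6
Reactants: 10 6-methylhept-5-en-2-one
Product: 12 6-methylhepta-1,5-dien-2-yl trifluoromethanesulfonate, via lithium enolate 11 (not isolated)
Conditions: LDA, THF, −78 °C; PhNTf2, −78 to 0 °C; aq. NH4Cl
Reagents that add atoms: N-phenylbis(trifluoromethanesulfonimide), O=S(=O)(N(c1ccccc1)S(=O)(=O)C(F)(F)F)C(F)(F)F
Why: Kinetic deprotonation of the methyl ketone by LDA at −78 °C gives the less substituted enolate, which is O-sulfonylated by PhNTf2 to the 1,1-disubstituted enol triflate (enol triflate formation).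

Step 7
Reactants: 12 6-methylhepta-1,5-dien-2-yl trifluoromethanesulfonate; 13 pent-4-ynal
Product: 15 rac-10-methyl-6-methylideneundec-9-en-1-yn-5-ol, via alkenylchromium dichloride 14 (not isolated)
Conditions: CrCl2 (4 equiv), NiCl2 (1 mol%), DMF, rt
Reagents that add atoms: none
Why: Nozaki–Hiyama–Kishi coupling in which zerovalent nickel inserts into the C–OTf bond, transmetalation gives a trivalent alkenylchromium species that adds chemoselectively to the aldehyde without deprotonating the alkyne, and the racemic carbinol is of no concern because the centre is reset in steps 8 and 9.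

Step 8
Reactants: 15 rac-10-methyl-6-methylideneundec-9-en-1-yn-5-ol
Product: 16 10-methyl-6-methylideneundec-9-en-1-yn-5-one
Conditions: Dess–Martin periodinane, NaHCO3, CH2Cl2, 0 °C
Reagents that add atoms: none
Why: Dess–Martin oxidation converts the allylic alcohol into the α-methylene ketone under buffered, non-isomerising conditions, and the sensitive enone is used without storage.

Step 9
Reactants: 16 10-methyl-6-methylideneundec-9-en-1-yn-5-one
Product: 17 (5R)-10-methyl-6-methylideneundec-9-en-1-yn-5-ol
Conditions: (S)-2-methyl-CBS-oxazaborolidine (0.2 equiv), catecholborane (1.5 equiv), toluene, −78 °C; MeOH quench, aq. NaOH wash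
Reagents that add atoms: none
Why: Corey–Bakshi–Shibata reduction in which the ketone binds the oxazaborolidine boron anti to its larger, α-branched alkenyl substituent and hydride is delivered from coordinated catecholborane to one face, which with the (S)-catalyst should give the (5R)-alcohol, while catecholborane at −78 °C does not hydroborate the alkenes or the alkyne.

Step 10
Reactants: 17 (5R)-10-methyl-6-methylideneundec-9-en-1-yn-5-ol
Product: 19 (1E,5R)-1-iodo-2,10-dimethyl-6-methylideneundeca-1,9-dien-5-ol, via alkenylalane 18 (not isolated)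
Conditions: AlMe3 (3 equiv), Cp2ZrCl2 (0.3 equiv), CH2Cl2, 0 °C to rt; then I2, THF, −30 to 0 °C; aq. Rochelle salt
Reagents that add atoms: trimethylaluminium, C[Al](C)C; iodine, II
Why: Negishi zirconium-catalysed carboalumination adds methyl and aluminium syn across the terminal alkyne with methyl on the internal carbon, and iodinolysis of the C–Al bond with retention gives the (E)-iodoalkene, the hydroxyl being carried as its aluminium alkoxide and the 1,1-di- and trisubstituted alkenes being inert.

**Union and end game**

Step 11
Reactants: 9 methyl 2-[(2R,5R)-5-ethenyloxan-2-yl]prop-2-enoate; 19 (1E,5R)-1-iodo-2,10-dimethyl-6-methylideneundeca-1,9-dien-5-ol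
Product: 21 methyl 2-[(2R,5S)-5-[(3E,7R)-7-hydroxy-4,12-dimethyl-8-methylidenetrideca-3,11-dien-1-yl]oxan-2-yl]prop-2-enoate, via alkylborane 20 (not isolated)
Conditions: 9, 9-BBN (1.1 equiv), THF, 0 °C to rt; then aq. Cs2CO3, 19, PdCl2(dppf) (5 mol%), AsPh3, DMF, rt
Reagents that add atoms: none
Why: B-alkyl Suzuki–Miyaura coupling in which 9-BBN should hydroborate the monosubstituted C5 vinyl group anti-Markovnikov much faster than the electron-poor, α-branched acrylate, and the resulting alkylborane couples with the alkenyl iodide with retention of the (E)-geometry, no stereocentre being touched.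

Step 12
Reactants: 21 methyl 2-[(2R,5S)-5-[(3E,7R)-7-hydroxy-4,12-dimethyl-8-methylidenetrideca-3,11-dien-1-yl]oxan-2-yl]prop-2-enoate
Product: 23 2-[(2R,5S)-5-[(3E,7R)-7-hydroxy-4,12-dimethyl-8-methylidenetrideca-3,11-dien-1-yl]oxan-2-yl]prop-2-enoic acid, via lithium carboxylate 22 (not isolated)
Conditions: LiOH, THF/MeOH/H2O, 0 °C to rt; then 1 M HCl to pH 4, 0 °C
Reagents that add atoms: lithium hydroxide, [Li+].[OH-]
Why: Saponification of the methyl ester by hydroxide (acyl–oxygen cleavage) followed by mild acidification gives the acid, the reversible conjugate addition of hydroxide to the acrylate and the allylic alcohol being uncritical at this temperature and pH.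

**Compound list**

1 | pent-4-enal | C=CCCC=O | starting material
2 | allyltrimethylsilane | C=CC[Si](C)(C)C | starting material
3 | (4E)-6-(trimethylsilyl)hex-4-enal | C[Si](C)(C)C/C=C/CCC=O | intermediate
4 | 1,1,1,3,3,3-hexafluoropropan-2-yl prop-2-enoate | C=CC(=O)OC(C(F)(F)F)C(F)(F)F | starting material
5 | 1,1,1,3,3,3-hexafluoropropan-2-yl (3R,6E)-3-hydroxy-2-methylidene-8-(trimethylsilyl)oct-6-enoate | C[Si](C)(C)C/C=C/CC[C@H](C(=C)C(=O)OC(C(F)(F)F)C(F)(F)F)O | intermediate
6 | methyl (3R,6E)-3-hydroxy-2-methylidene-8-(trimethylsilyl)oct-6-enoate | C[Si](C)(C)C/C=C/CC[C@H](C(=C)C(=O)OC)O | intermediate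
7 | methyl (3R,6E)-3-[(2-methoxyethoxy)methoxy]-2-methylidene-8-(trimethylsilyl)oct-6-enoate | C[Si](C)(C)C/C=C/CC[C@H](C(=C)C(=O)OC)OCOCCOC | intermediate
8 | oxocarbenium ion [(3R,6E)-1-methoxy-2-methylidene-1-oxo-8-(trimethylsilyl)oct-6-en-3-yl](methylidene)oxonium (formed in the flask) | C[Si](C)(C)C/C=C/CC[C@H](C(=C)C(=O)OC)[O+]=C | intermediate
9 | methyl 2-[(2R,5R)-5-ethenyloxan-2-yl]prop-2-enoate | C=C[C@H]1CC[C@H](C(=C)C(=O)OC)OC1 | intermediate
10 | 6-methylhept-5-en-2-one | CC(=O)CCC=C(C)C | starting material
11 | lithium 6-methylhepta-1,5-dien-2-olate (formed in the flask) | [Li+].[O-]C(=C)CCC=C(C)C | intermediate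
12 | 6-methylhepta-1,5-dien-2-yl trifluoromethanesulfonate | C=C(CCC=C(C)C)OS(=O)(=O)C(F)(F)F | intermediate
13 | pent-4-ynal | C#CCCC=O | starting material
14 | dichloro(6-methylhepta-1,5-dien-2-yl)chromium, trivalent chromium (formed in the flask) | C=C(CCC=C(C)C)[Cr](Cl)Cl | intermediate
15 | rac-10-methyl-6-methylideneundec-9-en-1-yn-5-ol | C=C(CCC=C(C)C)C(O)CCC#C | intermediate
16 | 10-methyl-6-methylideneundec-9-en-1-yn-5-one | C=C(CCC=C(C)C)C(=O)CCC#C | intermediate
17 | (5R)-10-methyl-6-methylideneundec-9-en-1-yn-5-ol | C=C(CCC=C(C)C)[C@H](O)CCC#C | intermediate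
18 | dimethylaluminium (1E,5R)-1-(dimethylalumanyl)-2,10-dimethyl-6-methylideneundeca-1,9-dien-5-olate (formed in the flask) | C=C(CCC=C(C)C)[C@H](O[Al](C)C)CC/C(C)=C/[Al](C)C | intermediate
19 | (1E,5R)-1-iodo-2,10-dimethyl-6-methylideneundeca-1,9-dien-5-ol | C=C(CCC=C(C)C)[C@H](O)CC/C(C)=C/I | intermediate
20 | methyl 2-[(2R,5S)-5-[2-(9-borabicyclo[3.3.1]nonan-9-yl)ethyl]oxan-2-yl]prop-2-enoate (formed in the flask) | B1(CC[C@H]2CC[C@H](C(=C)C(=O)OC)OC2)C3CCCC1CCC3 | intermediate
21 | methyl 2-[(2R,5S)-5-[(3E,7R)-7-hydroxy-4,12-dimethyl-8-methylidenetrideca-3,11-dien-1-yl]oxan-2-yl]prop-2-enoate | C=C(CCC=C(C)C)[C@H](O)CC/C(C)=C/CC[C@H]1CC[C@H](C(=C)C(=O)OC)OC1 | intermediate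
22 | lithium 2-[(2R,5S)-5-[(3E,7R)-7-hydroxy-4,12-dimethyl-8-methylidenetrideca-3,11-dien-1-yl]oxan-2-yl]prop-2-enoate (formed in the flask) | C=C(CCC=C(C)C)[C@H](O)CC/C(C)=C/CC[C@H]1CC[C@H](C(=C)C(=O)[O-])OC1.[Li+] | intermediate
23 | 2-[(2R,5S)-5-[(3E,7R)-7-hydroxy-4,12-dimethyl-8-methylidenetrideca-3,11-dien-1-yl]oxan-2-yl]prop-2-enoic acid (CNP0278566.2) | C=C(CCC=C(C)C)[C@H](O)CC/C(C)=C/CC[C@H]1CC[C@H](C(=C)C(=O)O)OC1 | target

**Step count and risks**

Total step count: 12.
Longest linear sequence: 7 steps (steps 1, 2, 3, 4, 5, 11, 12; the side-chain arm, steps 6 to 10 followed by 11 and 12, is equally long).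

Three steps most likely to fail:

1. Step 5 (key step). What may go wrong: ionisation of the acetal in the wrong sense (loss of the whole MEM group, returning 6), chloride capture or protodesilylation before ring closure, or an insufficient preference for the chair with both groups equatorial, in which case the 2,5-cis isomer would have to be separated. Fallback: the cation is assembled by condensation instead of by ionisation of a preformed acetal. The fallback sets out from alcohol 6, which is silylated (TMSCl, imidazole, CH2Cl2) to methyl (3R,6E)-2-methylidene-8-(trimethylsilyl)-3-[(trimethylsilyl)oxy]oct-6-enoate F1. F1 is then treated with 1,3,5-trioxane and catalytic TMSOTf in CH2Cl2 at −78 °C (intramolecular silyl-modified Sakurai reaction). The silyl ether oxygen condenses with formaldehyde to the same oxocarbenium ion 8, which can only form in the desired sense, and cyclisation rejoins the route at 9.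

2. Step 11. What may go wrong: competing hydroboration or conjugate reduction of the acrylate by 9-BBN, or erosion of the acrylate under the basic coupling conditions. Fallback: the acrylate is masked during the coupling. The fallback sets out from 9, which takes up thiophenol (PhSH, catalytic Et3N, CH2Cl2) to give methyl 2-[(2R,5R)-5-ethenyloxan-2-yl]-3-(phenylsulfanyl)propanoate F2, as a mixture of epimers at the new α-carbon that is of no consequence. Hydroboration with 9-BBN gives methyl 2-[(2R,5S)-5-[2-(9-borabicyclo[3.3.1]nonan-9-yl)ethyl]oxan-2-yl]-3-(phenylsulfanyl)propanoate F3. Coupling with 19 under the conditions of step 11 gives methyl 2-[(2R,5S)-5-[(3E,7R)-7-hydroxy-4,12-dimethyl-8-methylidenetrideca-3,11-dien-1-yl]oxan-2-yl]-3-(phenylsulfanyl)propanoate F4. Selective sulfur oxidation (NaIO4, MeOH/H2O, 0 °C) gives the sulfoxide methyl 3-(benzenesulfinyl)-2-[(2R,5S)-5-[(3E,7R)-7-hydroxy-4,12-dimethyl-8-methylidenetrideca-3,11-dien-1-yl]oxan-2-yl]propanoate F5. Thermal syn-elimination (toluene, CaCO3, 110 °C) regenerates the acrylate and rejoins the route at 21.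

3. Step 9. What may go wrong: poor facial selectivity because the two ketone substituents are not differentiated well enough, or oligomerisation of the α-methylene ketone 16 before it is reduced.

Further compounds
F1 | step 5 | methyl (3R,6E)-2-methylidene-8-(trimethylsilyl)-3-[(trimethylsilyl)oxy]oct-6-enoate | C[Si](C)(C)C/C=C/CC[C@H](C(=C)C(=O)OC)O[Si](C)(C)C
F2 | step 11 | methyl 2-[(2R,5R)-5-ethenyloxan-2-yl]-3-(phenylsulfanyl)propanoate (both epimers at the α-carbon) | C=C[C@H]1CC[C@H](C(CSc2ccccc2)C(=O)OC)OC1
F3 | step 11 | methyl 2-[(2R,5S)-5-[2-(9-borabicyclo[3.3.1]nonan-9-yl)ethyl]oxan-2-yl]-3-(phenylsulfanyl)propanoate | B1(CC[C@H]2CC[C@H](C(CSc3ccccc3)C(=O)OC)OC2)C4CCCC1CCC4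
F4 | step 11 | methyl 2-[(2R,5S)-5-[(3E,7R)-7-hydroxy-4,12-dimethyl-8-methylidenetrideca-3,11-dien-1-yl]oxan-2-yl]-3-(phenylsulfanyl)propanoate | C=C(CCC=C(C)C)[C@H](O)CC/C(C)=C/CC[C@H]1CC[C@H](C(CSc2ccccc2)C(=O)OC)OC1
F5 | step 11 | methyl 3-(benzenesulfinyl)-2-[(2R,5S)-5-[(3E,7R)-7-hydroxy-4,12-dimethyl-8-methylidenetrideca-3,11-dien-1-yl]oxan-2-yl]propanoate | C=C(CCC=C(C)C)[C@H](O)CC/C(C)=C/CC[C@H]1CC[C@H](C(CS(=O)c2ccccc2)C(=O)OC)OC1
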